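Remark on the chemistry: atom numbers (C5, C20 and so on) are the heavy-atom positions in the SMILES of the target 49; 2-bromo-3-methylbut-1-ene (30) and the small reagents listed under "Reagents that add atoms" are assumed to be catalogue items.

## Analysis of the target

Bisglaucumlide K (49) is a biscembranoid built on a tetrasubstituted cyclohexene (C5, C26, C27, C28, C30, C52). This ring is fused through C5–C26 to an upper 14-membered carbocycle and through C30–C52 to a lower 14-membered carbocycle, which is bridged by an oxane (O53 between C40 and C46). There are nine stereocentres. The ring triad C5/C26/C52 has the C5 ester cis to the C51 alkenyl arm and trans to the C24 acyl group. The lower ring carries C32, C37, C40, C43 and C46, with a 2,6-trans oxane and both tertiary carbinols anti to the neighbouring ring C–O bond, the pattern left by two trans-epoxide openings. C20 sits alone in the upper ring, too far from the other centres to be controlled by them. Three E-trisubstituted olefins (C9=C10, C14=C15, C49=C51) and the tetrasubstituted C28=C30 bond must be made with defined geometry. Sensitive features are the C17/C24 1,4-diketone with epimerisable C20 and C26, the C7 enone, the secondary acetate beside a free tertiary alcohol, and the γ-relationship between the C3 ester and any free hydroxyl on C7 or C24, which invites lactonisation. The difficulty is to close two macrocycles on a congested core with a quaternary C5 while keeping these groups intact. The strategy rests on the 1,4-dicarbonyl unit C17/C24 inside the upper ring: an acyl radical at C17 and a C19=C20 enone are its natural halves.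

## Retrosynthetic reasoning

49 to 48: the C17–C19 bond is cut. It is the only bond of the upper ring that joins two carbonyl-flanked carbons through an unsubstituted CH2, so a polarity-matched union of a C17 acyl radical with the C19 terminus of an enone is available. Cutting here leaves every other stereocentre and ring in place and creates only C20, which stays correctable. The forward step must close a 14-membered ring by 14-endo addition and deliver hydrogen to C20.

48 back to 41: no skeletal bond is cut. The selenoester comes from acid 47. The acid, the acetate and the free tertiary alcohols arise from 41 through 42–46 by oxidation-state and protecting-group changes, ordered so that no free hydroxyl sits γ to the C3 ester for long and so that the acetate is introduced only after the last hydride or organometallic step.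

41 to 33 and 40: the C7–C9 bond is cut, between an aldehyde carbon and an alkenyl iodide. The chain 40 carries both E olefins of the upper arm ready-made. The forward coupling must be selective for the aldehyde in the presence of an enone and an ester.

33 to 29 and 30 (through 32): the C20–C24 bond is cut, giving an aldehyde and a 2-isopropylvinyl nucleophile. This brings in the whole enone acceptor in one addition, followed by oxidation.

27 to 25: the lower ring is opened at C48–C49, an sp3–sp2 bond next to the trisubstituted olefin. Cutting here lets the olefin geometry be fixed beforehand in an alkenyl iodide and transferred with retention, and the ring closure creates no stereocentre.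

25 back to 16 and 20 (through 21–23): the cyclohexene is disconnected at C5–C52 and C26–C27 as a Diels–Alder adduct. The dienophile 20 carries a formyl group on C5 so that one carbonyl group dictates regiochemistry, endo orientation and catalyst binding. The formyl group is later oxidised to the C3 ester.

16 to 13: the diene is taken apart at C52–C51 and C30–C28. Both bonds arise from a trans-diiodide (14) of the terminal alkyne, which guarantees that C51 ends cis to C31, the geometry the cycloaddition needs.

13 to 11: the C31–C32 bond is cut between an aldehyde and a propargyl donor. This avoids the regiochemical ambiguity of an allyl nucleophile on the finished ring and sets C32 in an open-chain Felkin–Anh addition.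

11 back to 1 (through 10–2): the oxane with C37, C40, C43 and C46 is traced to the bis-epoxide 4 of diol 3, itself from geranyl acetate 1. Two reagent-controlled epoxidations set all four centres, and one acid-mediated cascade converts them into the ring.

20 comes from 17 through 19 by a condensation that sets the E geometry thermodynamically. 40 comes from 34 through 36 by a syn-carbometalation and a stabilised Wittig reaction that fix both E olefins.

## Alternatives that were turned down

Alternative 1: The lower ring is cut at C31–C32. In the forward sense the C32 aldehyde of the seco compound A1, activated by a boron Lewis acid, is attacked by the exocyclic methylene carbon C31 of a tertiary allylsilane (silicon on C28). The SE2' process closes the lower 14-membered ring, moves the olefin to C28=C30 and gives the homoallylic alcohol A2.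
- For it: one step forms the ring, the C32 carbinol and the tetrasubstituted olefin, and an open transition state should follow the same Felkin–Anh sense that the target requires.
- Against it: A1 needs a silyl-bearing quaternary C28 and an exocyclic methylene, an arrangement no cycloaddition delivers directly. The tertiary allylsilane is prone to protodesilylation, and a macrocyclic transition state may override acyclic stereocontrol at C32.
- Comparison: on economy for the lower ring it is stronger than the chosen route, which spends several steps on C32 and a separate ring closure. It leaves the whole triketone ring still to be made, though. The chosen strategy offers a lower ring closed without creating a stereocentre, and places the decisive step on the upper ring at the very end.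

Alternative 2: The oxane is cut at O53–C40. In the forward sense the free C46 hydroxyl of the bis-macrocyclic epoxy alcohol A3 opens the trans C37/C40 epoxide at C40 under Brønsted or titanium Lewis acid, giving A4, the deacetyl target still silylated at O45.
- For it: the opening is stereospecific, it mirrors the likely biogenesis, and a lower ring without the bridge is more flexible and should close more easily.
- Against it: a trisubstituted epoxide and free hydroxyls must survive both macrocyclisations and all enone chemistry. In the finished bicycle the backside trajectory at C40 is not assured, transannular olefin participation or 7-endo attack at C37 can compete, and acetylation and desilylation still follow.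
- Comparison: on convergence and elegance it is at least as strong. The chosen route uses the same C–O bond formation, but at step 4 on a ten-carbon substrate where failure is cheap, and so keeps acid away from the complete skeleton.

Alternative 3: The upper ring is cut at C20–C24. In the forward sense a tin Lewis acid ionises the C24 acid chloride A5, the terminal isopropylidene olefin C20=C21 attacks the acylium ion and chloride traps the C21 cation, giving the chloro triketone A6.
- For it: the reaction type is established for cembrane rings, it can be tested early on a simple cyclohexene, and it needs neither tin hydride nor selenium; on these points it is stronger.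
- Against it: the acylium ion sits on a hindered carbon next to enolisable C26. The ring olefin C28=C30 is the better nucleophile and lies within reach for a transannular closure. C20 is formed without control, and the tertiary chloride must be removed. The whole lower half would then have to be built around a macrocyclic triketone with epimerisable centres.
- Comparison: the chosen strategy forms the ring at an unhindered CH2 terminus under neutral conditions, gives the correct oxidation level at C20/C21 directly, and leaves nothing but a possible equilibration after the key step.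

Key step: step 40

## Steps

Step 1
Reactants: 1 geranyl acetate
Product: 2 (2E,6E)-8-hydroxy-3,7-dimethylocta-2,6-dien-1-yl acetate
Conditions: SeO2 (10 mol %), t-BuOOH, salicylic acid (10 mol %), CH2Cl2, rt
Reagents that add atoms: tert-butyl hydroperoxide CC(C)(C)OO; selenium dioxide O=[Se]=O (oxygen relay)
Why: Riley allylic oxidation (ene reaction then [2,3]-shift) attacks the E-methyl group of the electron-rich distal olefin; the allylic acetate deactivates the proximal olefin, so the E-allylic alcohol should form selectively.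

Step 2
Reactants: 2 (2E,6E)-8-hydroxy-3,7-dimethylocta-2,6-dien-1-yl acetate
Product: 3 (2E,6E)-2,6-dimethylocta-2,6-diene-1,8-diol
Conditions: K2CO3, MeOH, rt
Reagents that add atoms: none
Why: Base-catalysed transesterification removes the acetate and leaves both E olefins untouched.

Step 3
Reactants: 3 (2E,6E)-2,6-dimethylocta-2,6-diene-1,8-diol
Product: 4 (2S,3S,6S,7S)-2,3:6,7-diepoxy-2,6-dimethyloctane-1,8-diol
Conditions: Ti(OiPr)4, L-(+)-diethyl tartrate, t-BuOOH, 4 Å MS, CH2Cl2, −20 °C
Reagents that add atoms: tert-butyl hydroperoxide CC(C)(C)OO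
Why: Twofold Sharpless asymmetric epoxidation; L-(+)-tartrate delivers oxygen to the same face of both E-allylic alcohols, which fixes the precursors of C37, C40, C43 and C46, and two reagent-controlled events raise the enantiopurity of the bis-epoxide.

Step 4
Reactants: 4 (2S,3S,6S,7S)-2,3:6,7-diepoxy-2,6-dimethyloctane-1,8-diol
Product: 6 (2S)-2-[(2R,5R,6S)-6-(hydroxymethyl)-5-[(4-methoxyphenyl)methoxy]-5-methyloxan-2-yl]propane-1,2-diol, via hydroxy epoxide 5 (not isolated)
Conditions: 4-methoxybenzyl alcohol (5 equiv), camphorsulfonic acid (10 mol %), CH2Cl2, 0 °C to rt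
Reagents that add atoms: 4-methoxybenzyl alcohol COc1ccc(CO)cc1
Why: Acid-catalysed alcoholysis opens the C43/C46 epoxide at the tertiary carbon C43 with inversion; the freed C46 hydroxyl then opens the second epoxide 6-exo at C40 with inversion, attack at C37 being disfavoured by ring size and by the adjacent hydroxymethyl group. This epoxide-opening cascade sets C40 and C43, gives the 2,6-trans oxane and leaves O45 masked.

Step 5
Reactants: 6 (2S)-2-[(2R,5R,6S)-6-(hydroxymethyl)-5-[(4-methoxyphenyl)methoxy]-5-methyloxan-2-yl]propane-1,2-diol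
Product: 7 [(2S,3R,6R)-6-[(4S)-2-(4-methoxyphenyl)-4-methyl-1,3-dioxolan-4-yl]-3-[(4-methoxyphenyl)methoxy]-3-methyloxan-2-yl]methanol (both acetal epimers)
Conditions: 4-MeOC6H4CH(OMe)2, pyridinium p-toluenesulfonate, CH2Cl2, rt
Reagents that add atoms: 4-methoxybenzaldehyde dimethyl acetal COc1ccc(cc1)C(OC)OC
Why: Acid-catalysed transacetalisation; only the C32/C37 1,2-diol can form a five-membered benzylidene acetal, so the C47 hydroxyl stays free.

Step 6
Reactants: 7 [(2S,3R,6R)-6-[(4S)-2-(4-methoxyphenyl)-4-methyl-1,3-dioxolan-4-yl]-3-[(4-methoxyphenyl)methoxy]-3-methyloxan-2-yl]methanol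
Product: 8 (2R,3R,6R)-6-[(4S)-2-(4-methoxyphenyl)-4-methyl-1,3-dioxolan-4-yl]-3-[(4-methoxyphenyl)methoxy]-3-methyloxane-2-carbaldehyde
Conditions: Dess–Martin periodinane, NaHCO3, CH2Cl2, 0 °C
Reagents that add atoms: none
Why: Buffered Dess–Martin oxidation gives the α-alkoxy aldehyde under conditions that should not epimerise C46.

Step 7
Reactants: 8 (2R,3R,6R)-6-[(4S)-2-(4-methoxyphenyl)-4-methyl-1,3-dioxolan-4-yl]-3-[(4-methoxyphenyl)methoxy]-3-methyloxane-2-carbaldehyde
Product: 9 (4S)-4-[(2R,5R,6S)-6-ethenyl-5-[(4-methoxyphenyl)methoxy]-5-methyloxan-2-yl]-2-(4-methoxyphenyl)-4-methyl-1,3-dioxolane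
Conditions: Ph3PCH3Br, KN(SiMe3)2, THF, −78 to 0 °C
Reagents that add atoms: methyltriphenylphosphonium bromide C[P+](c1ccccc1)(c1ccccc1)c1ccccc1.[Br-]
Why: Wittig methylenation introduces C48; the non-stabilised ylide adds to the aldehyde at low temperature faster than it enolises it, so C46 should be retained.

Step 8
Reactants: 9 (4S)-4-[(2R,5R,6S)-6-ethenyl-5-[(4-methoxyphenyl)methoxy]-5-methyloxan-2-yl]-2-(4-methoxyphenyl)-4-methyl-1,3-dioxolane
Product: 10 (2S)-2-[(2R,5R,6S)-6-ethenyl-5-[(4-methoxyphenyl)methoxy]-5-methyloxan-2-yl]-2-[(4-methoxyphenyl)methoxy]propan-1-ol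
Conditions: i-Bu2AlH (3 equiv), CH2Cl2, −78 to 0 °C
Reagents that add atoms: none
Why: Reductive acetal opening; aluminium binds the less hindered primary oxygen, so hydride delivery leaves the 4-methoxybenzyl group on the tertiary O39 and frees the C32 hydroxyl.

Step 9
Reactants: 10 (2S)-2-[(2R,5R,6S)-6-ethenyl-5-[(4-methoxyphenyl)methoxy]-5-methyloxan-2-yl]-2-[(4-methoxyphenyl)methoxy]propan-1-ol
Product: 11 (2R)-2-[(2R,5R,6S)-6-ethenyl-5-[(4-methoxyphenyl)methoxy]-5-methyloxan-2-yl]-2-[(4-methoxyphenyl)methoxy]propanal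
Conditions: Dess–Martin periodinane, NaHCO3, CH2Cl2, rt
Reagents that add atoms: none
Why: Dess–Martin oxidation of the neopentyl-type primary alcohol; the aldehyde has no α-hydrogen and cannot epimerise.

Step 10
Reactants: 11 (2R)-2-[(2R,5R,6S)-6-ethenyl-5-[(4-methoxyphenyl)methoxy]-5-methyloxan-2-yl]-2-[(4-methoxyphenyl)methoxy]propanal
Product: 12 (2S,3S)-2-[(2R,5R,6S)-6-ethenyl-5-[(4-methoxyphenyl)methoxy]-5-methyloxan-2-yl]-2-[(4-methoxyphenyl)methoxy]hex-5-yn-3-ol
Conditions: allenyl-SnBu3, BF3·OEt2, CH2Cl2, −78 °C
Reagents that add atoms: allenyltributylstannane C=C=C[Sn](CCCC)(CCCC)CCCC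
Why: Lewis acid-promoted SE2' propargylation gives only the homopropargylic alcohol and forms C31–C32; with the monodentate boron Lewis acid the addition should follow the Felkin–Anh model (attack anti to the C37–O bond, past the methyl group), which gives the C32 configuration of the target.

Step 11
Reactants: 12 (2S,3S)-2-[(2R,5R,6S)-6-ethenyl-5-[(4-methoxyphenyl)methoxy]-5-methyloxan-2-yl]-2-[(4-methoxyphenyl)methoxy]hex-5-yn-3-ol
Product: 13 tert-butyldimethylsilyl ether of 12 at O33 [(2R,3S)-hex-5-yn-3-yl silyl ether]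
Conditions: t-BuMe2SiOTf, 2,6-lutidine, CH2Cl2, 0 °C
Reagents that add atoms: tert-butyldimethylsilyl trifluoromethanesulfonate CC(C)(C)[Si](C)(C)OS(=O)(=O)C(F)(F)F
Why: Silylation with the triflate caps the hindered C32 hydroxyl for the oxidations, hydride and organometallic steps that follow; an acetate would not survive them.

Step 12
Reactants: 13 tert-butyldimethylsilyl ether of 12
Product: 14 (5E)-5,6-diiodohex-5-ene analogue of 13 (E-1,2-diiodoalkene at C30/C52)
Conditions: I2 (1.3 equiv), CH2Cl2, rt, dark
Reagents that add atoms: iodine II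
Why: Anti addition of iodine to the terminal alkyne through an iodonium ion gives the E-diiodide; isolated alkenes add iodine only reversibly, and the anisyl rings are not iodinated without an activator.

Step 13
Reactants: 14 (5E)-5,6-diiodohex-5-ene analogue of 13
Product: 15 (5E)-5-iodonon-5-en-7-yne analogue of 13 (propynyl on C52; iodine on C30)
Conditions: propyne (THF solution), Pd(PPh3)2Cl2 (5 mol %), CuI (10 mol %), i-Pr2NH, THF, 0 °C to rt
Reagents that add atoms: propyne CC#C
Why: Sonogashira coupling; oxidative addition is faster at the unhindered terminal C–I bond than at the internal one and proceeds with retention, so C51 ends cis to C31.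

Step 14
Reactants: 15 (5E)-5-iodonon-5-en-7-yne analogue of 13
Product: 16 diene: (5E)-5-(prop-1-en-2-yl)non-5-en-7-yne analogue of 13 (C27=C28–C30=C52 with C51 outside)
Conditions: isopropenyl-B(pin), Pd(dppf)Cl2 (5 mol %), K3PO4, THF/H2O, 50 °C
Reagents that add atoms: isopropenylboronic acid pinacol ester CC(=C)B1OC(C)(C)C(C)(C)O1
Why: Suzuki–Miyaura coupling with retention at C30 completes the 2,3-disubstituted diene with the isopropenyl group trans to C51, the geometry required for the cycloaddition.

Step 15
Reactants: 17 butane-1,4-diol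
Product: 18 4-(triethylsilyloxy)butan-1-ol
Conditions: NaH (1.0 equiv), THF, rt; then Et3SiCl (1.0 equiv)
Reagents that add atoms: chlorotriethylsilane CC[Si](Cl)(CC)CC
Why: Monosilylation through the sparingly soluble monosodium alkoxide, which reacts once; the triethylsilyl group is chosen because it can later be oxidised off directly.

Step 16
Reactants: 18 4-(triethylsilyloxy)butan-1-ol
Product: 19 4-(triethylsilyloxy)butanal
Conditions: Dess–Martin periodinane, NaHCO3, CH2Cl2, 0 °C
Reagents that add atoms: none
Why: Buffered Dess–Martin oxidation of a primary alcohol; the silyl ether is stable to it.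

Step 17
Reactants: 19 4-(triethylsilyloxy)butanal
Product: 20 ethyl (2E)-3-formyl-5-(triethylsilyloxy)pent-2-enoate
Conditions: ethyl glyoxylate (toluene solution), pyrrolidine (20 mol %), PhCO2H (20 mol %), CH2Cl2, rt to 40 °C
Reagents that add atoms: ethyl glyoxylate CCOC(=O)C=O
Why: Amine-catalysed cross-aldol condensation (enamine addition to the non-enolisable glyoxylate, then dehydration); the E isomer with formyl trans to the ester is the thermodynamic product and the amine equilibrates the pair.

Step 18
Reactants: 16 diene; 20 ethyl (2E)-3-formyl-5-(triethylsilyloxy)pent-2-enoate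
Product: 21 Diels–Alder aldehyde: ethyl (1S,2S,3S)-2-formyl-5-methyl-3-(prop-1-yn-1-yl)-2-[2-(triethylsilyloxy)ethyl]cyclohex-4-ene-1-carboxylate bearing the C31–C48 chain of 16 on ring carbon C30
Conditions: (R)-diphenylprolinol-derived B-o-tolyl oxazaborolidine (20 mol %), Tf2NH (18 mol %), CH2Cl2, −78 to −40 °C
Reagents that add atoms: none
Why: Chiral oxazaborolidinium-catalysed Diels–Alder reaction of a 2-substituted enal; the activated formyl group makes C26 the electrophilic terminus, so the most nucleophilic diene carbon C27 bonds to C26 and C52 to C5. The endo-formyl transition state places C3 cis to C51, and the E dienophile geometry places C24 trans to C3; the catalyst shields one enal face and so sets the absolute configuration of C5, C26 and C52 (the antipodal catalyst is used if the first run shows the opposite sense).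

Step 19
Reactants: 21 Diels–Alder aldehyde
Product: 22 carboxylic acid (C3 CO2H; otherwise as 21)
Conditions: NaClO2, NaH2PO4, 2-methylbut-2-ene, t-BuOH/H2O, rt
Reagents that add atoms: sodium chlorite [Na+].[O-]Cl=O
Why: Pinnick oxidation of the non-enolisable quaternary aldehyde; the scavenger protects the olefins from hypochlorous acid.

Step 20
Reactants: 22 carboxylic acid
Product: 23 1-ethyl 2-methyl diester (C3 CO2Me; C24 CO2Et; otherwise as 21)
Conditions: Me3SiCHN2, MeOH/toluene, 0 °C
Reagents that add atoms: (trimethylsilyl)diazomethane C[Si](C)(C)C=[N+]=[N-]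
Why: Diazoalkane esterification proceeds through O-alkylation of the carboxylate and is insensitive to the steric hindrance at C5.

Step 21
Reactants: 23 1-ethyl 2-methyl diester
Product: 25 alkenyl iodide (C52 bears the (E)-2-iodoprop-1-enyl group; otherwise as 23), via alkenylstannane 24 (not isolated)
Conditions: Bu3SnH, Pd(PPh3)2Cl2 (3 mol %), THF, 0 °C; then I2, CH2Cl2, 0 °C
Reagents that add atoms: iodine II
Why: Palladium-catalysed syn-hydrostannation places tin on the methyl-bearing alkyne carbon C49, away from the congested ring carbon C52, and iododestannylation proceeds with retention; this fixes C50 cis to C52 and leaves the terminal vinyl group untouched.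

Step 22
Reactants: 25 alkenyl iodide
Product: 27 macrocyclic diester (lower 14-membered ring closed at C48–C49; C5 CO2Me and CH2CH2OSiEt3; C26 CO2Et; O33 silyl; O39 and O45 4-methoxybenzyl; configuration as in 49), via alkylborane 26 (not isolated)
Conditions: 9-BBN-H, THF, rt; then Pd(dppf)Cl2 (20 mol %), AsPh3, Cs2CO3, DMF/THF/H2O, 1 mM, rt
Reagents that add atoms: none
Why: Anti-Markovnikov hydroboration of the only monosubstituted olefin, then intramolecular B-alkyl Suzuki–Miyaura coupling with retention at C49, closes the ring and gives the E-trisubstituted olefin C49=C51 without creating a stereocentre.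

Step 23
Reactants: 27 macrocyclic diester
Product: 28 primary alcohol (C24 CH2OH; otherwise as 27)
Conditions: i-Bu2AlH (2.2 equiv), CH2Cl2, −78 °C
Reagents that add atoms: none
Why: Hydride reduction of the more accessible C24 ethyl ester; the C3 methyl ester on the quaternary carbon between two tertiary ring carbons should be spared, and the trans relationship of C24 and C3 slows lactonisation.

Step 24
Reactants: 28 primary alcohol
Product: 29 aldehyde (C24 CHO; otherwise as 27)
Conditions: Dess–Martin periodinane, NaHCO3, CH2Cl2, 0 °C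
Reagents that add atoms: none
Why: Buffered Dess–Martin oxidation, run at once after step 23, keeps the α-stereocentre C26 intact.

Step 25
Reactants: 29 aldehyde; 30 2-bromo-3-methylbut-1-ene
Product: 32 allylic alcohol (C24 carbinol bearing the 3-methylbut-1-en-2-yl group; both C24 epimers), via alkenylmagnesium bromide 31 (not isolated)
Conditions: 30, Mg, THF; then CeCl3, −78 °C; then 29, −78 °C
Reagents that add atoms: none
Why: 1,2-Addition of the alkenyl organometallic forms C20–C24; the cerium reagent is less basic than the Grignard reagent and so suppresses enolisation at C26. The new carbinol centre is removed by oxidation in the next step.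

Step 26
Reactants: 32 allylic alcohol
Product: 33 keto aldehyde (C7 CHO; C24 enone with C19=C20; otherwise as 27)
Conditions: (COCl)2, DMSO, CH2Cl2, −78 to −30 °C; then Et3N, −78 to 0 °C
Reagents that add atoms: none
Why: Swern conditions cleave a primary triethylsilyl ether and oxidise it in the same flask, so the free γ-hydroxy ester at C7 is never present; the C24 carbinol is oxidised to the enone at the same time.

Step 27
Reactants: 34 pent-4-yn-1-ol
Product: 36 (4E)-5-iodo-4-methylpent-4-en-1-ol, via alkenylalane 35 (not isolated)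
Conditions: Me3Al, Cp2ZrCl2 (25 mol %), CH2Cl2, rt; then I2, THF, −30 °C
Reagents that add atoms: trimethylaluminium C[Al](C)C; iodine II
Why: Negishi carboalumination adds methyl and aluminium syn with methyl on the internal carbon; iodinolysis with retention gives the E iodide that becomes C9=C10.

Step 28
Reactants: 36 (4E)-5-iodo-4-methylpent-4-en-1-ol
Product: 37 (4E)-5-iodo-4-methylpent-4-enal
Conditions: Dess–Martin periodinane, CH2Cl2, rt
Reagents that add atoms: none
Why: Dess–Martin oxidation of a primary alcohol; the alkenyl iodide is inert.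

Step 29
Reactants: 37 (4E)-5-iodo-4-methylpent-4-enal
Product: 38 ethyl (2E,6E)-7-iodo-2,6-dimethylhepta-2,6-dienoate
Conditions: Ph3P=C(Me)CO2Et, CH2Cl2, rt
Reagents that add atoms: ethyl 2-(triphenylphosphoranylidene)propanoate CCOC(=O)C(C)=P(c1ccccc1)(c1ccccc1)c1ccccc1
Why: Wittig reaction with a stabilised ylide gives the E enoate (C13 trans to C17), the geometry of C14=C15.

Step 30
Reactants: 38 ethyl (2E,6E)-7-iodo-2,6-dimethylhepta-2,6-dienoate
Product: 39 (2E,6E)-7-iodo-2,6-dimethylhepta-2,6-dien-1-ol
Conditions: i-Bu2AlH, CH2Cl2, −78 °C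
Reagents that add atoms: none
Why: 1,2-Reduction of the enoate to the allylic alcohol without touching the alkenyl iodide.

Step 31
Reactants: 39 (2E,6E)-7-iodo-2,6-dimethylhepta-2,6-dien-1-ol
Product: 40 tert-butyl{[(2E,6E)-7-iodo-2,6-dimethylhepta-2,6-dien-1-yl]oxy}dimethylsilane
Conditions: t-BuMe2SiCl, imidazole, DMF, rt
Reagents that add atoms: tert-butyldimethylsilyl chloride CC(C)(C)[Si](C)(C)Cl
Why: Standard silylation masks the C17 hydroxyl for the chromium-mediated coupling.

Step 32
Reactants: 33 keto aldehyde; 40 tert-butyl{[(2E,6E)-7-iodo-2,6-dimethylhepta-2,6-dien-1-yl]oxy}dimethylsilane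
Product: 41 C7 allylic alcohol (C7–C9 bond formed; both C7 epimers; C17 and O33 silyl ethers; C24 enone)
Conditions: CrCl2 (6 equiv), NiCl2 (2 mol %), DMSO/THF, rt
Reagents that add atoms: none
Why: Nozaki–Hiyama–Kishi coupling; the alkenylchromium reagent adds to the aldehyde only, with retention of the C9=C10 geometry, and tolerates the enone and the ester.

Step 33
Reactants: 41 C7 allylic alcohol
Product: 42 C7 enone (C7 ketone conjugated to C9=C10; otherwise as 41)
Conditions: Dess–Martin periodinane, NaHCO3, CH2Cl2, 0 °C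
Reagents that add atoms: none
Why: Prompt Dess–Martin oxidation removes the C7 carbinol before it can lactonise onto the C3 ester and erases the C7 epimer mixture.

Step 34
Reactants: 42 C7 enone
Product: 43 diol (free C17 and C32 hydroxyls; otherwise as 42)
Conditions: HF·pyridine, pyridine, THF, 0 °C to rt
Reagents that add atoms: none
Why: Buffered fluoride desilylation removes both tert-butyldimethylsilyl ethers; the 4-methoxybenzyl ethers, the enones and the ester are stable to it.

Step 35
Reactants: 43 diol
Product: 44 hydroxy enal (C17 CHO; C32 hydroxyl kept)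
Conditions: MnO2 (activated, excess), CH2Cl2, rt
Reagents that add atoms: none
Why: Manganese dioxide oxidises only the allylic C17 alcohol; the saturated secondary C32 alcohol is not touched.

Step 36
Reactants: 44 hydroxy enal
Product: 45 acetate (C32 OAc; otherwise as 44)
Conditions: Ac2O, 4-(dimethylamino)pyridine, pyridine, CH2Cl2, rt
Reagents that add atoms: acetic anhydride CC(=O)OC(C)=O
Why: Nucleophile-catalysed acylation of the only free hydroxyl; no hydride or organometallic step follows, so the acetate is now safe.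

Step 37
Reactants: 45 acetate
Product: 46 carboxylic acid (C17 CO2H; otherwise as 45)
Conditions: NaClO2, NaH2PO4, 2-methylbut-2-ene, t-BuOH/H2O, rt
Reagents that add atoms: sodium chlorite [Na+].[O-]Cl=O
Why: Pinnick oxidation converts the enal to the E-2-methyl enoic acid without isomerisation; the enones and the acetate tolerate the buffered conditions.

Step 38
Reactants: 46 carboxylic acid
Product: 47 dihydroxy acid (free O39 and O45 hydroxyls; C32 OAc; C17 CO2H)
Conditions: DDQ, CH2Cl2/pH 7 buffer, 0 °C to rt
Reagents that add atoms: none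
Why: Oxidative cleavage of both 4-methoxybenzyl ethers through the benzylic oxocarbenium ions; no neighbouring free hydroxyl is present to trap them as acetals.

Step 39
Reactants: 47 dihydroxy acid
Product: 48 phenyl selenoester (C17 C(=O)SePh with the C19=C20 enone; free tertiary hydroxyls)
Conditions: N-(phenylseleno)phthalimide, PBu3, CH2Cl2, −20 °C
Reagents that add atoms: N-(phenylseleno)phthalimide O=C1N([Se]c2ccccc2)C(=O)c2ccccc12
Why: The phosphine and the selenium reagent form a selenophosphonium salt that activates the acid as an acyloxyphosphonium ion, which selenolate then displaces; premixing the two reagents keeps free phosphine away from the α-methylene ketone, and the tertiary alcohols are too hindered to be acylated.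

Step 40
Reactants: 48 phenyl selenoester
Product: 49 bisglaucumlide K
Conditions: Bu3SnH (1.3 equiv), AIBN (0.2 equiv), benzene, 80 °C, syringe-pump addition over 8 h, final 2 mM
Reagents that add atoms: none
Why: The tributyltin radical abstracts the phenylseleno group of 48 and gives the C17 α,β-unsaturated acyl radical, which does not lose carbon monoxide because that would give a high-energy alkenyl radical. This nucleophilic radical adds to the unsubstituted, electron-poor terminus C19 of the 2-isopropyl enone; the tertiary α-keto radical at C20 then takes hydrogen from the stannane and the chain continues. The closest known reaction type is the acyl radical macrocyclisation of unsaturated phenyl selenoesters onto terminal enones, used to close 14-membered cembranoid rings. The upper ring closes in the 14-endo-trig mode: attack at C20 would give a primary radical at a fully substituted carbon, and closure onto C9/C10 or C14/C15 would force an E olefin into a six- or seven-membered ring. C20 is set in the hydrogen-transfer step, where the stannane should approach the planar radical from the outer face of the new macrocycle; the centre lies α to the C24 ketone and stays correctable. The step needs selenium abstraction to outrun stannyl addition to the two enones, which the fast selenium transfer secures, and ring closure to outrun direct reduction of the acyl radical, which slow addition at high dilution secures. The free hydroxyls, the acetate and the methyl ester are inert under these neutral conditions.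

## Compound list

1 | geranyl acetate | CC(C)=CCC/C(C)=C/COC(C)=O | starting material
2 | (2E,6E)-8-hydroxy-3,7-dimethylocta-2,6-dien-1-yl acetate | OC/C(C)=C/CC/C(C)=C/COC(C)=O | intermediate
3 | (2E,6E)-2,6-dimethylocta-2,6-diene-1,8-diol | OC/C(C)=C/CC/C(C)=C/CO | intermediate
4 | (2S,3S,6S,7S)-2,3:6,7-diepoxy-2,6-dimethyloctane-1,8-diol | OC[C@]1(C)O[C@H]1CC[C@]2(C)O[C@H]2CO | intermediate
5 | (2S,3R)-5-[(2S,3S)-3-(hydroxymethyl)-3-methyloxiran-2-yl]-3-[(4-methoxyphenyl)methoxy]-3-methylpentane-1,2-diol (not isolated) | OC[C@]1(C)O[C@H]1CC[C@@](C)(OCc2ccc(OC)cc2)[C@@H](O)CO | intermediate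
6 | (2S)-2-[(2R,5R,6S)-6-(hydroxymethyl)-5-[(4-methoxyphenyl)methoxy]-5-methyloxan-2-yl]propane-1,2-diol | OC[C@](C)(O)[C@H]1CC[C@@](C)(OCc2ccc(OC)cc2)[C@H](CO)O1 | intermediate
7 | [(2S,3R,6R)-6-[(4S)-2-(4-methoxyphenyl)-4-methyl-1,3-dioxolan-4-yl]-3-[(4-methoxyphenyl)methoxy]-3-methyloxan-2-yl]methanol (acetal epimers) | COc1ccc(cc1)C2OC[C@](C)(O2)[C@H]3CC[C@@](C)(OCc4ccc(OC)cc4)[C@H](CO)O3 | intermediate
8 | (2R,3R,6R)-6-[(4S)-2-(4-methoxyphenyl)-4-methyl-1,3-dioxolan-4-yl]-3-[(4-methoxyphenyl)methoxy]-3-methyloxane-2-carbaldehyde | COc1ccc(cc1)C2OC[C@](C)(O2)[C@H]3CC[C@@](C)(OCc4ccc(OC)cc4)[C@H](C=O)O3 | intermediate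
9 | (4S)-4-[(2R,5R,6S)-6-ethenyl-5-[(4-methoxyphenyl)methoxy]-5-methyloxan-2-yl]-2-(4-methoxyphenyl)-4-methyl-1,3-dioxolane | COc1ccc(cc1)C2OC[C@](C)(O2)[C@H]3CC[C@@](C)(OCc4ccc(OC)cc4)[C@H](C=C)O3 | intermediate
10 | (2S)-2-[(2R,5R,6S)-6-ethenyl-5-[(4-methoxyphenyl)methoxy]-5-methyloxan-2-yl]-2-[(4-methoxyphenyl)methoxy]propan-1-ol | OC[C@](C)(OCc1ccc(OC)cc1)[C@H]2CC[C@@](C)(OCc3ccc(OC)cc3)[C@H](C=C)O2 | intermediate
11 | (2R)-2-[(2R,5R,6S)-6-ethenyl-5-[(4-methoxyphenyl)methoxy]-5-methyloxan-2-yl]-2-[(4-methoxyphenyl)methoxy]propanal | O=C[C@](C)(OCc1ccc(OC)cc1)[C@H]2CC[C@@](C)(OCc3ccc(OC)cc3)[C@H](C=C)O2 | intermediate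
12 | (2S,3S)-2-[(2R,5R,6S)-6-ethenyl-5-[(4-methoxyphenyl)methoxy]-5-methyloxan-2-yl]-2-[(4-methoxyphenyl)methoxy]hex-5-yn-3-ol | C#CC[C@H](O)[C@](C)(OCc1ccc(OC)cc1)[C@H]2CC[C@@](C)(OCc3ccc(OC)cc3)[C@H](C=C)O2 | intermediate
13 | tert-butyl{[(2R,3S)-2-[(2R,5R,6S)-6-ethenyl-5-[(4-methoxyphenyl)methoxy]-5-methyloxan-2-yl]-2-[(4-methoxyphenyl)methoxy]hex-5-yn-3-yl]oxy}dimethylsilane | C#CC[C@H](O[Si](C)(C)C(C)(C)C)[C@](C)(OCc1ccc(OC)cc1)[C@H]2CC[C@@](C)(OCc3ccc(OC)cc3)[C@H](C=C)O2 | intermediate
14 | (5E)-5,6-diiodohex-5-en-3-yl analogue of 13 | I/C=C(/I)C[C@H](O[Si](C)(C)C(C)(C)C)[C@](C)(OCc1ccc(OC)cc1)[C@H]2CC[C@@](C)(OCc3ccc(OC)cc3)[C@H](C=C)O2 | intermediate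
15 | (5E)-5-iodonon-5-en-7-yn-3-yl analogue of 13 | CC#C/C=C(/I)C[C@H](O[Si](C)(C)C(C)(C)C)[C@](C)(OCc1ccc(OC)cc1)[C@H]2CC[C@@](C)(OCc3ccc(OC)cc3)[C@H](C=C)O2 | intermediate
16 | diene: (5E)-5-(prop-1-en-2-yl)non-5-en-7-yn-3-yl analogue of 13 | CC#C/C=C(/C(C)=C)C[C@H](O[Si](C)(C)C(C)(C)C)[C@](C)(OCc1ccc(OC)cc1)[C@H]2CC[C@@](C)(OCc3ccc(OC)cc3)[C@H](C=C)O2 | intermediate
17 | butane-1,4-diol | OCCCCO | starting material
18 | 4-(triethylsilyloxy)butan-1-ol | OCCCCO[Si](CC)(CC)CC | intermediate
19 | 4-(triethylsilyloxy)butanal | O=CCCCO[Si](CC)(CC)CC | intermediate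
20 | ethyl (2E)-3-formyl-5-(triethylsilyloxy)pent-2-enoate | CCOC(=O)/C=C(/C=O)CCO[Si](CC)(CC)CC | intermediate
21 | Diels–Alder aldehyde: ethyl (1S,2S,3S)-2-formyl-5-methyl-3-(prop-1-yn-1-yl)-2-[2-(triethylsilyloxy)ethyl]cyclohex-4-ene-1-carboxylate with the chain of 16 on ring carbon 4 | O=C[C@]1(CCO[Si](CC)(CC)CC)[C@@H](C(=O)OCC)CC(C)=C(C[C@H](O[Si](C)(C)C(C)(C)C)[C@](C)(OCc2ccc(OC)cc2)[C@H]3CC[C@@](C)(OCc4ccc(OC)cc4)[C@H](C=C)O3)[C@@H]1C#CC | intermediate
22 | carboxylic acid from 21 (C3 CO2H) | OC(=O)[C@]1(CCO[Si](CC)(CC)CC)[C@@H](C(=O)OCC)CC(C)=C(C[C@H](O[Si](C)(C)C(C)(C)C)[C@](C)(OCc2ccc(OC)cc2)[C@H]3CC[C@@](C)(OCc4ccc(OC)cc4)[C@H](C=C)O3)[C@@H]1C#CC | intermediate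
23 | 1-ethyl 2-methyl diester (C3 CO2Me, C24 CO2Et) | COC(=O)[C@]1(CCO[Si](CC)(CC)CC)[C@@H](C(=O)OCC)CC(C)=C(C[C@H](O[Si](C)(C)C(C)(C)C)[C@](C)(OCc2ccc(OC)cc2)[C@H]3CC[C@@](C)(OCc4ccc(OC)cc4)[C@H](C=C)O3)[C@@H]1C#CC | intermediate
24 | alkenylstannane: (E)-2-(tributylstannyl)prop-1-enyl on C52 (not isolated) | COC(=O)[C@]1(CCO[Si](CC)(CC)CC)[C@@H](C(=O)OCC)CC(C)=C(C[C@H](O[Si](C)(C)C(C)(C)C)[C@](C)(OCc2ccc(OC)cc2)[C@H]3CC[C@@](C)(OCc4ccc(OC)cc4)[C@H](C=C)O3)[C@@H]1/C=C(\C)[Sn](CCCC)(CCCC)CCCC | intermediate
25 | alkenyl iodide: (E)-2-iodoprop-1-enyl on C52 | COC(=O)[C@]1(CCO[Si](CC)(CC)CC)[C@@H](C(=O)OCC)CC(C)=C(C[C@H](O[Si](C)(C)C(C)(C)C)[C@](C)(OCc2ccc(OC)cc2)[C@H]3CC[C@@](C)(OCc4ccc(OC)cc4)[C@H](C=C)O3)[C@@H]1/C=C(\C)I | intermediate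
26 | alkylborane: B-(C48)-9-borabicyclo[3.3.1]nonane adduct of 25 (not isolated) | COC(=O)[C@]1(CCO[Si](CC)(CC)CC)[C@@H](C(=O)OCC)CC(C)=C(C[C@H](O[Si](C)(C)C(C)(C)C)[C@](C)(OCc2ccc(OC)cc2)[C@H]3CC[C@@](C)(OCc4ccc(OC)cc4)[C@H](CCB5C6CCCC5CCC6)O3)[C@@H]1/C=C(\C)I | intermediate
27 | macrocyclic diester: cyclohexene fused to the oxane-bridged lower 14-membered ring; C5 CO2Me and CH2CH2OSiEt3; C26 CO2Et; O33 tert-butyldimethylsilyl; O39 and O45 4-methoxybenzyl; configuration as in 49 | COC(=O)[C@]1(CCO[Si](CC)(CC)CC)[C@@H](C(=O)OCC)CC(C)=C2C[C@H](O[Si](C)(C)C(C)(C)C)[C@](C)(OCc3ccc(OC)cc3)[C@H]4CC[C@@](C)(OCc5ccc(OC)cc5)[C@H](CC/C(C)=C/[C@H]12)O4 | intermediate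
28 | primary alcohol: 27 with C24 CH2OH | COC(=O)[C@]1(CCO[Si](CC)(CC)CC)[C@@H](CO)CC(C)=C2C[C@H](O[Si](C)(C)C(C)(C)C)[C@](C)(OCc3ccc(OC)cc3)[C@H]4CC[C@@](C)(OCc5ccc(OC)cc5)[C@H](CC/C(C)=C/[C@H]12)O4 | intermediate
29 | aldehyde: 27 with C24 CHO | COC(=O)[C@]1(CCO[Si](CC)(CC)CC)[C@@H](C=O)CC(C)=C2C[C@H](O[Si](C)(C)C(C)(C)C)[C@](C)(OCc3ccc(OC)cc3)[C@H]4CC[C@@](C)(OCc5ccc(OC)cc5)[C@H](CC/C(C)=C/[C@H]12)O4 | intermediate
30 | 2-bromo-3-methylbut-1-ene | CC(C)C(Br)=C | starting material
31 | (3-methylbut-1-en-2-yl)magnesium bromide (not isolated) | CC(C)C(=C)[Mg]Br | intermediate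
32 | allylic alcohol: 27 with C24 CH(OH)C(=CH2)CH(CH3)2 (C24 epimers) | COC(=O)[C@]1(CCO[Si](CC)(CC)CC)[C@@H](C(O)C(=C)C(C)C)CC(C)=C2C[C@H](O[Si](C)(C)C(C)(C)C)[C@](C)(OCc3ccc(OC)cc3)[C@H]4CC[C@@](C)(OCc5ccc(OC)cc5)[C@H](CC/C(C)=C/[C@H]12)O4 | intermediate
33 | keto aldehyde: C7 CHO and C24 2-isopropyl enone on the lower bicycle | COC(=O)[C@]1(CC=O)[C@@H](C(=O)C(=C)C(C)C)CC(C)=C2C[C@H](O[Si](C)(C)C(C)(C)C)[C@](C)(OCc3ccc(OC)cc3)[C@H]4CC[C@@](C)(OCc5ccc(OC)cc5)[C@H](CC/C(C)=C/[C@H]12)O4 | intermediate
34 | pent-4-yn-1-ol | C#CCCCO | starting material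
35 | alkenylalane from carboalumination of 34 (not isolated) | C[Al](C)OCCC/C(C)=C/[Al](C)C | intermediate
36 | (4E)-5-iodo-4-methylpent-4-en-1-ol | OCCC/C(C)=C/I | intermediate
37 | (4E)-5-iodo-4-methylpent-4-enal | O=CCC/C(C)=C/I | intermediate
38 | ethyl (2E,6E)-7-iodo-2,6-dimethylhepta-2,6-dienoate | CCOC(=O)/C(C)=C/CC/C(C)=C/I | intermediate
39 | (2E,6E)-7-iodo-2,6-dimethylhepta-2,6-dien-1-ol | OC/C(C)=C/CC/C(C)=C/I | intermediate
40 | tert-butyl{[(2E,6E)-7-iodo-2,6-dimethylhepta-2,6-dien-1-yl]oxy}dimethylsilane | CC(C)(C)[Si](C)(C)OC/C(C)=C/CC/C(C)=C/I | intermediate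
41 | C7 allylic alcohol with the full C6–C17 arm (C7 epimers; C17 and O33 silyl ethers) | COC(=O)[C@]1(CC(O)/C=C(\C)CC/C=C(\C)CO[Si](C)(C)C(C)(C)C)[C@@H](C(=O)C(=C)C(C)C)CC(C)=C2C[C@H](O[Si](C)(C)C(C)(C)C)[C@](C)(OCc3ccc(OC)cc3)[C@H]4CC[C@@](C)(OCc5ccc(OC)cc5)[C@H](CC/C(C)=C/[C@H]12)O4 | intermediate
42 | C7 enone (silyl ethers at C17 and O33) | COC(=O)[C@]1(CC(=O)/C=C(\C)CC/C=C(\C)CO[Si](C)(C)C(C)(C)C)[C@@H](C(=O)C(=C)C(C)C)CC(C)=C2C[C@H](O[Si](C)(C)C(C)(C)C)[C@](C)(OCc3ccc(OC)cc3)[C@H]4CC[C@@](C)(OCc5ccc(OC)cc5)[C@H](CC/C(C)=C/[C@H]12)O4 | intermediate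
43 | diol: free C17 and C32 hydroxyls | COC(=O)[C@]1(CC(=O)/C=C(\C)CC/C=C(\C)CO)[C@@H](C(=O)C(=C)C(C)C)CC(C)=C2C[C@H](O)[C@](C)(OCc3ccc(OC)cc3)[C@H]4CC[C@@](C)(OCc5ccc(OC)cc5)[C@H](CC/C(C)=C/[C@H]12)O4 | intermediate
44 | hydroxy enal: C17 CHO, C32 OH | COC(=O)[C@]1(CC(=O)/C=C(\C)CC/C=C(\C)C=O)[C@@H](C(=O)C(=C)C(C)C)CC(C)=C2C[C@H](O)[C@](C)(OCc3ccc(OC)cc3)[C@H]4CC[C@@](C)(OCc5ccc(OC)cc5)[C@H](CC/C(C)=C/[C@H]12)O4 | intermediate
45 | acetate: C32 OAc, C17 CHO | COC(=O)[C@]1(CC(=O)/C=C(\C)CC/C=C(\C)C=O)[C@@H](C(=O)C(=C)C(C)C)CC(C)=C2C[C@H](OC(C)=O)[C@](C)(OCc3ccc(OC)cc3)[C@H]4CC[C@@](C)(OCc5ccc(OC)cc5)[C@H](CC/C(C)=C/[C@H]12)O4 | intermediate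
46 | carboxylic acid: C17 CO2H, O39 and O45 4-methoxybenzyl | COC(=O)[C@]1(CC(=O)/C=C(\C)CC/C=C(\C)C(=O)O)[C@@H](C(=O)C(=C)C(C)C)CC(C)=C2C[C@H](OC(C)=O)[C@](C)(OCc3ccc(OC)cc3)[C@H]4CC[C@@](C)(OCc5ccc(OC)cc5)[C@H](CC/C(C)=C/[C@H]12)O4 | intermediate
47 | dihydroxy acid: C17 CO2H, free O39 and O45 hydroxyls | COC(=O)[C@]1(CC(=O)/C=C(\C)CC/C=C(\C)C(=O)O)[C@@H](C(=O)C(=C)C(C)C)CC(C)=C2C[C@H](OC(C)=O)[C@](C)(O)[C@H]3CC[C@@](C)(O)[C@H](CC/C(C)=C/[C@H]12)O3 | intermediate
48 | phenyl selenoester (key-step precursor): C17 C(=O)SePh, C19=C20 enone | COC(=O)[C@]1(CC(=O)/C=C(\C)CC/C=C(\C)C(=O)[Se]c2ccccc2)[C@@H](C(=O)C(=C)C(C)C)CC(C)=C2C[C@H](OC(C)=O)[C@](C)(O)[C@H]3CC[C@@](C)(O)[C@H](CC/C(C)=C/[C@H]12)O3 | intermediate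
49 | bisglaucumlide K (5S,20S,26S,32S,37R,40R,43R,46S,52S in SMILES-order numbering) | COC(=O)[C@]12CC(=O)/C=C(\C)CC/C=C(\C)C(=O)C[C@@H](C(C)C)C(=O)[C@H]1CC(C)=C1C[C@H](OC(C)=O)[C@](C)(O)[C@H]3CC[C@@](C)(O)[C@H](CC/C(C)=C/[C@@H]12)O3 | target

## Step count and least certain steps

Total step count: 40. Longest linear sequence: 32 steps (steps 1–14, 18–26 and 32–40, from geranyl acetate 1 to 49).

Step 40 (key step). The most likely failures are hydrogen transfer to the acyl radical before it finds C19 (direct reduction), and unselective hydrogen delivery to the C20 radical. A slower hydrogen donor such as (Me3Si)3SiH is the first adjustment. The fallback changes the control element from kinetic to thermodynamic. It sets out from 48: the ring-closed material, which would contain 20-epi-bisglaucumlide K F11, is stirred with DBU in toluene at room temperature so that the centre α to the C24 ketone equilibrates, and the route comes back at 49. This assumes the natural C20 configuration is the more stable one in the ring, and the same base treatment would also expose C26, which is likewise α to C24.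

Step 18 (Diels–Alder). The risks are sequestration of the cationic catalyst by the ether oxygens of 16, slow bond formation at the quaternary C5, and therefore poor facial or endo selectivity. The fallback gives up reagent control and uses the enantiopure chain as the resolving element. It sets out from 16 and 20 with Me2AlCl in CH2Cl2 at −78 °C; the two endo adducts, 21 and its ring diastereomer F9 (opposite configuration at C5, C26 and C52), are both single enantiomers and are separated on silica. The route comes back at 21.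

Step 4 (epoxide cascade). The likely failure is attack of the external alcohol on the second epoxide before the ring closes, or competing closure through the primary C47 hydroxyl. The fallback separates the events and sets out from 2:
- Sharpless epoxidation (L-(+)-tartrate) of the single free allylic alcohol gives the epoxy alcohol acetate F1, which is silylated to the silyl ether F2.
- Methanolysis gives the allylic alcohol F3, and a second Sharpless epoxidation gives the bis-epoxide F4, in which only the left epoxide is part of an epoxy alcohol.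
- Ti(OiPr)4-mediated opening with 4-methoxybenzyl alcohol at C43 gives the diol F5, and camphorsulfonic acid closes the oxane to the silyl ether F6.
- Bu4NF removes the silyl group, and the route comes back at 6.

Step 22 (macrocyclisation). The risks are intermolecular coupling, protodeboronation, and slow transmetalation while the ring strain builds. The fallback uses a different ring-closing event on the same two carbons and sets out from 25. An intramolecular Heck reaction (Pd(OAc)2, P(o-tolyl)3, K2CO3, Bu4NCl, DMF, high dilution) joins C49 to C48 and gives the macrocyclic 1,3-diene F10. Diimide, generated from 2-nitrobenzenesulfonyl hydrazide and Et3N, then reduces the disubstituted C47=C48 bond chemoselectively, and the route comes back at 27.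

Step 10 (propargylation). The risk is poor Felkin–Anh selectivity, because the α-oxygen carries a benzylic ether and not a silyl group. The fallback replaces carbon-nucleophile control by hydride control and sets out from the mixture of 12 and its C32 epimer F7. Dess–Martin oxidation gives the ynone F8, and Zn(BH4)2 reduces it under chelation between O33 and O39, with hydride entering from the methyl side. This gives the required C32 configuration, and the route comes back at 12.

## Further compounds

F1 | step 4 | [(2E)-5-[(2S,3S)-3-(hydroxymethyl)-3-methyloxiran-2-yl]-3-methylpent-2-en-1-yl] acetate | OC[C@]1(C)O[C@H]1CC/C(C)=C/COC(C)=O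
F2 | step 4 | tert-butyldimethylsilyl ether of F1 | CC(C)(C)[Si](C)(C)OC[C@]1(C)O[C@H]1CC/C(C)=C/COC(C)=O
F3 | step 4 | deacetylated allylic alcohol from F2 | CC(C)(C)[Si](C)(C)OC[C@]1(C)O[C@H]1CC/C(C)=C/CO
F4 | step 4 | mono-silylated (2S,3S,6S,7S)-bis-epoxide | CC(C)(C)[Si](C)(C)OC[C@]1(C)O[C@H]1CC[C@]2(C)O[C@H]2CO
F5 | step 4 | C43 4-methoxybenzyl ether diol with intact C37/C40 epoxide | CC(C)(C)[Si](C)(C)OC[C@]1(C)O[C@H]1CC[C@@](C)(OCc2ccc(OC)cc2)[C@@H](O)CO
F6 | step 4 | O-silyl derivative of 6 at the C32 oxygen | CC(C)(C)[Si](C)(C)OC[C@](C)(O)[C@H]1CC[C@@](C)(OCc2ccc(OC)cc2)[C@H](CO)O1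
F7 | step 10 | C32 epimer of 12 | C#CC[C@@H](O)[C@](C)(OCc1ccc(OC)cc1)[C@H]2CC[C@@](C)(OCc3ccc(OC)cc3)[C@H](C=C)O2
F8 | step 10 | C32 ynone from 12 and F7 | C#CCC(=O)[C@](C)(OCc1ccc(OC)cc1)[C@H]2CC[C@@](C)(OCc3ccc(OC)cc3)[C@H](C=C)O2
F9 | step 18 | ring diastereomer of 21 (opposite configuration at C5, C26, C52) | O=C[C@@]1(CCO[Si](CC)(CC)CC)[C@H](C(=O)OCC)CC(C)=C(C[C@H](O[Si](C)(C)C(C)(C)C)[C@](C)(OCc2ccc(OC)cc2)[C@H]3CC[C@@](C)(OCc4ccc(OC)cc4)[C@H](C=C)O3)[C@H]1C#CC
F10 | step 22 | macrocyclic 47E,49E-diene from Heck closure of 25 | COC(=O)[C@]1(CCO[Si](CC)(CC)CC)[C@@H](C(=O)OCC)CC(C)=C2C[C@H](O[Si](C)(C)C(C)(C)C)[C@](C)(OCc3ccc(OC)cc3)[C@H]4CC[C@@](C)(OCc5ccc(OC)cc5)[C@H](/C=C/C(C)=C/[C@H]12)O4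
F11 | step 40 | 20-epi-bisglaucumlide K | COC(=O)[C@]12CC(=O)/C=C(\C)CC/C=C(\C)C(=O)C[C@H](C(C)C)C(=O)[C@H]1CC(C)=C1C[C@H](OC(C)=O)[C@](C)(O)[C@H]3CC[C@@](C)(O)[C@H](CC/C(C)=C/[C@@H]12)O3
A1 | alternative 1 | seco aldehyde with tertiary allylsilane at C28 and exocyclic C30=C31 | COC(=O)[C@]1(CCO[Si](C)(C)C(C)(C)C)[C@@H](CO[Si](C)(C)C(C)(C)C)CC(C)([Si](C)(C)C)C(=C)[C@@H]1/C=C(\C)CC[C@@H]2O[C@H](CC[C@@]2(C)O[Si](CC)(CC)CC)[C@@](C)(O[Si](CC)(CC)CC)C=O
A2 | alternative 1 | lower macrocycle with free C32 hydroxyl | COC(=O)[C@]1(CCO[Si](C)(C)C(C)(C)C)[C@@H](CO[Si](C)(C)C(C)(C)C)CC(C)=C2C[C@H](O)[C@](C)(O[Si](CC)(CC)CC)[C@H]3CC[C@@](C)(O[Si](CC)(CC)CC)[C@H](CC/C(C)=C/[C@H]12)O3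
A3 | alternative 2 | bis-macrocyclic C37/C40 epoxide with free C46 hydroxyl | COC(=O)[C@]12CC(=O)/C=C(\C)CC/C=C(\C)C(=O)C[C@@H](C(C)C)C(=O)[C@H]1CC(C)=C1C[C@H](O)[C@]3(C)O[C@H]3CC[C@@](C)(O[Si](CC)(CC)CC)[C@@H](O)CC/C(C)=C/[C@@H]12
A4 | alternative 2 | deacetyl target carrying the C43 triethylsilyl ether | COC(=O)[C@]12CC(=O)/C=C(\C)CC/C=C(\C)C(=O)C[C@@H](C(C)C)C(=O)[C@H]1CC(C)=C1C[C@H](O)[C@](C)(O)[C@H]3CC[C@@](C)(O[Si](CC)(CC)CC)[C@H](CC/C(C)=C/[C@@H]12)O3
A5 | alternative 3 | C24 acid chloride with terminal isopropylidene olefin | COC(=O)[C@]1(CC(=O)/C=C(\C)CC/C=C(\C)C(=O)CC=C(C)C)[C@@H](C(Cl)=O)CC(C)=C(COC(=O)C(C)(C)C)[C@@H]1COC(=O)C(C)(C)C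
A6 | alternative 3 | upper macrocycle with 2-chloroprop-2-yl group on C20 | COC(=O)[C@]12CC(=O)/C=C(\C)CC/C=C(\C)C(=O)C[C@@H](C(C)(C)Cl)C(=O)[C@H]1CC(C)=C(COC(=O)C(C)(C)C)[C@@H]2COC(=O)C(C)(C)C
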